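**Retrosynthetic overview**

1. Endgame: target ⇐ aryl silyl ether cleavage ⇐ hydroxyl-directed epoxidation of the C3=C4 alkene ⇐ C4 ketone (kinetic enol triflate, then methyl cross-coupling).
2. Key disconnection C1–C10: a 7-endo radical conjugate addition of the C10 α-hydroxyalkyl radical onto a 2-alkylcyclopent-2-enone closes the seven-membered ring and creates the tertiary carbinol and C1 in one step; C5 is then set by epimerisation next to the C4 ketone.
3. Cyclisation substrate ⇐ Evans–Tishchenko reaction of a β-hydroxy ketone with a 4-silyloxybenzaldehyde (puts the aroyl group on O-8 and frees the C10 carbinol).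
4. β-Hydroxy ketone ⇐ proline aldol with acetone (C8) ⇐ enamine-catalysed α-alkylation of 3-methylbutanal with 2-(bromomethyl)cyclopent-2-enone (C7).
5. Ring order: the five-membered ring is bought as a cyclopentenone; the seven-membered ring is formed in the radical step.

Assumption: the given SMILES fixes the absolute configuration; locants follow guaiane numbering (C1/C5 ring fusion, C2–C4 five-membered ring, C6–C10 seven-membered ring, C14 = methyl on C10, C15 = methyl on C4), and 1 and 7 are bought as such.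

**Route**

Step 1
Reactants: 1 2-(hydroxymethyl)cyclopent-2-en-1-one
Product: 2 2-(bromomethyl)cyclopent-2-en-1-one
Conditions: PBr3 (0.4 equiv), Et2O, 0 °C
Reagents that add atoms: phosphorus tribromide, BrP(Br)Br
Why: SN2 bromination of the primary allylic alcohol via its phosphite ester; no stereocentre is formed.

Step 2
Reactants: 2 2-(bromomethyl)cyclopent-2-en-1-one; 3 3-methylbutanal
Product: 4 (2S)-3-methyl-2-[(5-oxocyclopent-1-en-1-yl)methyl]butanal
Conditions: (S)-α,α-diphenylprolinol trimethylsilyl ether (20 mol%), DABCO (1.0 equiv), excess aldehyde (3.0 equiv), CH2Cl2, 23 °C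
Reagents that add atoms: none
Why: Enamine-catalysed asymmetric α-alkylation by an SN2'–SN2' (addition–elimination) path, of the type established for 2-(bromomethyl)acrylates; the enamine of the aldehyde attacks the DABCO-activated allyl ammonium salt of the bromide from the face away from the diarylsilyloxymethyl group, which sets C7 as S.

Step 3
Reactants: 4 (2S)-3-methyl-2-[(5-oxocyclopent-1-en-1-yl)methyl]butanal; 5 propan-2-one
Product: 6 (4R,5S)-4-hydroxy-6-methyl-5-[(5-oxocyclopent-1-en-1-yl)methyl]heptan-2-one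
Conditions: L-proline (30 mol%), acetone/DMSO 1:4, 4 → 23 °C
Reagents that add atoms: none
Why: Proline-catalysed direct aldol reaction (List–Barbas); the acetone enamine adds to the Re face of the α-branched aldehyde under catalyst control, giving the 4R carbinol (C8).

Step 4
Reactants: 7 (4-bromophenoxy)tri(propan-2-yl)silane
Product: 9 4-[tri(propan-2-yl)silyloxy]benzaldehyde, via aryllithium 8 (not isolated)
Conditions: n-BuLi, THF, −78 °C; DMF; 1 M HCl work-up
Reagents that add atoms: N,N-dimethylformamide, CN(C)C=O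
Why: Bromine–lithium exchange followed by formylation with DMF (Bouveault aldehyde synthesis); no stereocentre.

Step 5
Reactants: 6 (4R,5S)-4-hydroxy-6-methyl-5-[(5-oxocyclopent-1-en-1-yl)methyl]heptan-2-one; 9 4-[tri(propan-2-yl)silyloxy]benzaldehyde
Product: 10 (3S,4R,6S)-6-hydroxy-2-methyl-3-[(5-oxocyclopent-1-en-1-yl)methyl]heptan-4-yl 4-[tri(propan-2-yl)silyloxy]benzoate
Conditions: SmI2 (0.3 equiv, premixed with the aldehyde), excess aldehyde (4.0 equiv), THF, −10 °C; aq. NaHCO3
Reagents that add atoms: none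
Why: Evans–Tishchenko reaction; SmI2 first reduces a small part of the aldehyde to its pinacolate, the trivalent samarium alkoxide that is the actual catalyst, and the samarium-bound hemiacetal formed from the aldehyde and the C8 hydroxyl then delivers hydride intramolecularly to the ketone, so O-8 is acylated with the aroyl group of the target and the C10 carbinol is freed with 1,3-anti selectivity (6S; this centre is erased in step 6), while the enone is untouched because no divalent samarium remains.

Step 6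
Reactants: 10 (3S,4R,6S)-6-hydroxy-2-methyl-3-[(5-oxocyclopent-1-en-1-yl)methyl]heptan-4-yl 4-[tri(propan-2-yl)silyloxy]benzoate
Product: 12 (1R,5S,7S,8R,10R)-10-hydroxy-4-oxo-15-norguaian-8-yl 4-[tri(propan-2-yl)silyloxy]benzoate (trans-fused), via cis-fused ketone 11 (not isolated)
Conditions: [Ir(dF(CF3)ppy)2(dtbbpy)]PF6 (1 mol%), quinuclidine (10 mol%), Bu4N(H2PO4) (25 mol%), MeCN, blue LEDs, 25 °C; then DBU (0.3 equiv), 25 °C
Reagents that add atoms: none
Why: Proposed new method: the photo-generated quinuclidine radical cation abstracts the hydridic α-hydroxy C10–H of the only free carbinol (phosphate hydrogen bonding activates it, the α-acyloxy C8–H is deactivated), the nucleophilic α-hydroxyalkyl radical adds 7-endo to the enone β-carbon C1 (6-exo attack at the α-carbon is polarity-mismatched), the α-keto radical is reduced by divalent iridium to the enolate and protonated, and DBU then equilibrates C5 to the trans ring fusion; C1 (R) and C10 (R) are set in a twist-chair transition state with the C7 isopropyl and C8 aroyloxy groups pseudo-equatorial and the phosphate-bound hydroxyl turned away from the cyclopentenone ring; the closest known reaction types are the intermolecular α-C–H alkylation of alcohols with acrylates under the same triple catalysis and 7-endo Giese cyclisations onto α-substituted enones.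

Step 7
Reactants: 12 (1R,5S,7S,8R,10R)-10-hydroxy-4-oxo-15-norguaian-8-yl 4-[tri(propan-2-yl)silyloxy]benzoate
Product: 13 (1R,5S,7S,8R,10R)-10-hydroxy-4-[(trifluoromethanesulfonyl)oxy]-15-norguai-3-en-8-yl 4-[tri(propan-2-yl)silyloxy]benzoate
Conditions: KN(SiMe3)2 (2.2 equiv), PhNTf2 (1.2 equiv), THF, −78 °C; aq. NH4Cl
Reagents that add atoms: N-phenylbis(trifluoromethanesulfonimide), O=S(=O)(N(c1ccccc1)S(=O)(=O)C(F)(F)F)C(F)(F)F
Why: Kinetic enol triflate formation; the base removes the unhindered C3 proton rather than the ring-fusion C5 proton, fixing the double bond at C3=C4, while the second equivalent only holds O-10 as its alkoxide; no stereocentre changes.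

Step 8
Reactants: 13 (1R,5S,7S,8R,10R)-10-hydroxy-4-[(trifluoromethanesulfonyl)oxy]-15-norguai-3-en-8-yl 4-[tri(propan-2-yl)silyloxy]benzoate
Product: 14 (1R,5S,7S,8R,10R)-10-hydroxyguai-3-en-8-yl 4-[tri(propan-2-yl)silyloxy]benzoate
Conditions: Me2Zn (3 equiv), Pd(PPh3)4 (5 mol%), THF, 0 → 50 °C
Reagents that add atoms: dimethylzinc, C[Zn]C
Why: Negishi cross-coupling of the alkenyl triflate (oxidative addition to zerovalent palladium, transmetalation, reductive elimination) installs C15 without moving the alkene; ester, silyl ether and stereocentres are untouched.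

Step 9
Reactants: 14 (1R,5S,7S,8R,10R)-10-hydroxyguai-3-en-8-yl 4-[tri(propan-2-yl)silyloxy]benzoate
Product: 15 (1R,3R,4S,5S,7S,8R,10R)-3,4-epoxy-10-hydroxyguaian-8-yl 4-[tri(propan-2-yl)silyloxy]benzoate
Conditions: VO(acac)2 (5 mol%), t-BuOOH (1.5 equiv), CH2Cl2, 0 → 23 °C
Reagents that add atoms: tert-butyl hydroperoxide, CC(C)(C)OO
Why: Hydroxyl-directed vanadium-catalysed epoxidation (Sharpless–Michaelson); the C10 hydroxyl sits on the face of the cyclopentene cis to H-1 and delivers the peroxide oxygen there, setting C3 (R) and C4 (S); the resulting syn epoxy alcohol cannot cyclise to an ether.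

Step 10
Reactants: 15 (1R,3R,4S,5S,7S,8R,10R)-3,4-epoxy-10-hydroxyguaian-8-yl 4-[tri(propan-2-yl)silyloxy]benzoate
Product: 16 (1R,3R,4S,5S,7S,8R,10R)-3,4-epoxy-10-hydroxyguaian-8-yl 4-hydroxybenzoate (CNP0225095.2)
Conditions: Bu4NF (1.1 equiv), AcOH (1.1 equiv), THF, 0 °C
Reagents that add atoms: none
Why: Fluoride-mediated cleavage of the aryl silyl ether under buffered conditions; ester, epoxide and tertiary alcohol are left intact.

**Compound list**

1 | 2-(hydroxymethyl)cyclopent-2-en-1-one | OCC1=CCCC1=O | starting material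
2 | 2-(bromomethyl)cyclopent-2-en-1-one | BrCC1=CCCC1=O | intermediate
3 | 3-methylbutanal | CC(C)CC=O | starting material
4 | (2S)-3-methyl-2-[(5-oxocyclopent-1-en-1-yl)methyl]butanal | CC(C)[C@H](CC1=CCCC1=O)C=O | intermediate
5 | propan-2-one | CC(C)=O | starting material
6 | (4R,5S)-4-hydroxy-6-methyl-5-[(5-oxocyclopent-1-en-1-yl)methyl]heptan-2-one | CC(C)[C@H](CC1=CCCC1=O)[C@H](O)CC(C)=O | intermediate
7 | (4-bromophenoxy)tri(propan-2-yl)silane | Brc1ccc(O[Si](C(C)C)(C(C)C)C(C)C)cc1 | starting material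
8 | {4-[tri(propan-2-yl)silyloxy]phenyl}lithium | [Li]c1ccc(O[Si](C(C)C)(C(C)C)C(C)C)cc1 | intermediate
9 | 4-[tri(propan-2-yl)silyloxy]benzaldehyde | O=Cc1ccc(O[Si](C(C)C)(C(C)C)C(C)C)cc1 | intermediate
10 | (3S,4R,6S)-6-hydroxy-2-methyl-3-[(5-oxocyclopent-1-en-1-yl)methyl]heptan-4-yl 4-[tri(propan-2-yl)silyloxy]benzoate | CC(C)[C@H](CC1=CCCC1=O)[C@H](OC(=O)c1ccc(O[Si](C(C)C)(C(C)C)C(C)C)cc1)C[C@H](C)O | intermediate
11 | (1R,5R,7S,8R,10R)-10-hydroxy-4-oxo-15-norguaian-8-yl 4-[tri(propan-2-yl)silyloxy]benzoate (cis-fused; H-1 and H-5 cis) | CC(C)[C@@H]1C[C@@H]2[C@@H](CCC2=O)[C@](C)(O)C[C@H]1OC(=O)c1ccc(O[Si](C(C)C)(C(C)C)C(C)C)cc1 | intermediate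
12 | (1R,5S,7S,8R,10R)-10-hydroxy-4-oxo-15-norguaian-8-yl 4-[tri(propan-2-yl)silyloxy]benzoate (trans-fused; OH-10 cis to H-1, O-8 trans to OH-10, isopropyl trans to O-8) | CC(C)[C@@H]1C[C@H]2[C@@H](CCC2=O)[C@](C)(O)C[C@H]1OC(=O)c1ccc(O[Si](C(C)C)(C(C)C)C(C)C)cc1 | intermediate
13 | (1R,5S,7S,8R,10R)-10-hydroxy-4-[(trifluoromethanesulfonyl)oxy]-15-norguai-3-en-8-yl 4-[tri(propan-2-yl)silyloxy]benzoate | CC(C)[C@@H]1C[C@H]2[C@@H](CC=C2OS(=O)(=O)C(F)(F)F)[C@](C)(O)C[C@H]1OC(=O)c1ccc(O[Si](C(C)C)(C(C)C)C(C)C)cc1 | intermediate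
14 | (1R,5S,7S,8R,10R)-10-hydroxyguai-3-en-8-yl 4-[tri(propan-2-yl)silyloxy]benzoate | CC(C)[C@@H]1C[C@H]2[C@@H](CC=C2C)[C@](C)(O)C[C@H]1OC(=O)c1ccc(O[Si](C(C)C)(C(C)C)C(C)C)cc1 | intermediate
15 | (1R,3R,4S,5S,7S,8R,10R)-3,4-epoxy-10-hydroxyguaian-8-yl 4-[tri(propan-2-yl)silyloxy]benzoate (epoxide oxygen cis to H-1) | CC(C)[C@@H]1C[C@H]2[C@@H](C[C@H]3O[C@]32C)[C@](C)(O)C[C@H]1OC(=O)c1ccc(O[Si](C(C)C)(C(C)C)C(C)C)cc1 | intermediate
16 | (1R,3R,4S,5S,7S,8R,10R)-3,4-epoxy-10-hydroxyguaian-8-yl 4-hydroxybenzoate | CC(C)[C@@H]1C[C@H]2[C@@H](C[C@H]3O[C@]32C)[C@](C)(O)C[C@H]1OC(=O)c1ccc(O)cc1 | target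

**Step count and risks**

Total step count: 10. Longest linear sequence: 9 steps (1, 2, 3, 5, 6, 7, 8, 9, 10; step 4 is a one-step side branch).

Most likely to fail, first: step 6. The intramolecular 7-endo mode of the alcohol C–H alkylation is untested, the ketyl-type radical can be over-oxidised to the ketone, and the facial selectivity at C1/C10 and the cis/trans equilibrium at C5 are predictions. The fallback sets out from 10 and comes back at 12, and swaps the photocatalytic hydrogen abstraction for a tin-hydride radical translocation with a bulky oxygen substituent. 10 is silylated with (2-bromophenyl)chlorodimethylsilane (imidazole, DMF) to give the bromoaryl silyl ether (3S,4R,6S)-6-{[(2-bromophenyl)dimethylsilyl]oxy}-2-methyl-3-[(5-oxocyclopent-1-en-1-yl)methyl]heptan-4-yl 4-[tri(propan-2-yl)silyloxy]benzoate F3. Bu3SnH (syringe pump) and AIBN in benzene at 80 °C generate the aryl radical, which moves the radical site to C10 by 1,5-hydrogen transfer and cyclises onto the enone. After DBU equilibration this gives the O-silylated trans-fused ketone (1R,5S,7S,8R,10R)-10-[dimethyl(phenyl)silyloxy]-4-oxo-15-norguaian-8-yl 4-[tri(propan-2-yl)silyloxy]benzoate F4, whose silyl ether is cleaved with PPTS in MeOH to give 12.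

Second: step 9. Direction by a tertiary bishomoallylic hydroxyl is weak and the reagent may take the other face. The fallback sets out from 14 and comes back at 15. NBS in THF/H2O forms the bromonium ion on the face the oxidant prefers and water opens it at C4 from the opposite face, giving the bromohydrin (1R,3S,4S,5S,7S,8R,10R)-3-bromo-4,10-dihydroxyguaian-8-yl 4-[tri(propan-2-yl)silyloxy]benzoate F5. K2CO3 in acetone then closes the epoxide from the C4 oxygen with inversion at C3, which gives 15.

Third: step 2. The cyclic bromide 2 is less explored than the acrylate electrophiles, and conjugate addition or erosion of the aldehyde stereocentre may compete. The fallback sets out from 3 (with 2 as electrophile) and comes back at 4 by auxiliary-controlled azaenolate alkylation. 3 is condensed with (2R)-1-amino-2-(methoxymethyl)pyrrolidine to give the hydrazone (E)-N-[(2R)-2-(methoxymethyl)pyrrolidin-1-yl]-3-methylbutan-1-imine F1. Deprotonation with LiN(iPr)2 (THF, 0 °C) and alkylation with 2 at −100 °C gives the alkylated hydrazone (1E,2S)-N-[(2R)-2-(methoxymethyl)pyrrolidin-1-yl]-3-methyl-2-[(5-oxocyclopent-1-en-1-yl)methyl]butan-1-imine F2, and two-phase hydrolysis with aqueous oxalic acid releases 4.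

Further compounds
F1 | step 2 | (E)-N-[(2R)-2-(methoxymethyl)pyrrolidin-1-yl]-3-methylbutan-1-imine | COC[C@H]1CCCN1/N=C/CC(C)C
F2 | step 2 | (1E,2S)-N-[(2R)-2-(methoxymethyl)pyrrolidin-1-yl]-3-methyl-2-[(5-oxocyclopent-1-en-1-yl)methyl]butan-1-imine | COC[C@H]1CCCN1/N=C/[C@H](C(C)C)CC1=CCCC1=O
F3 | step 6 | (3S,4R,6S)-6-{[(2-bromophenyl)dimethylsilyl]oxy}-2-methyl-3-[(5-oxocyclopent-1-en-1-yl)methyl]heptan-4-yl 4-[tri(propan-2-yl)silyloxy]benzoate | CC(C)[C@H](CC1=CCCC1=O)[C@H](OC(=O)c1ccc(O[Si](C(C)C)(C(C)C)C(C)C)cc1)C[C@H](C)O[Si](C)(C)c1ccccc1Br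
F4 | step 6 | (1R,5S,7S,8R,10R)-10-[dimethyl(phenyl)silyloxy]-4-oxo-15-norguaian-8-yl 4-[tri(propan-2-yl)silyloxy]benzoate | CC(C)[C@@H]1C[C@H]2[C@@H](CCC2=O)[C@](C)(O[Si](C)(C)c2ccccc2)C[C@H]1OC(=O)c1ccc(O[Si](C(C)C)(C(C)C)C(C)C)cc1
F5 | step 9 | (1R,3S,4S,5S,7S,8R,10R)-3-bromo-4,10-dihydroxyguaian-8-yl 4-[tri(propan-2-yl)silyloxy]benzoate | CC(C)[C@@H]1C[C@H]2[C@@H](C[C@H](Br)[C@@]2(C)O)[C@](C)(O)C[C@H]1OC(=O)c1ccc(O[Si](C(C)C)(C(C)C)C(C)C)cc1
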